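**Retrosynthetic overview**

1. Numbering of the 3,7-dioxabicyclo[3.3.0]octane core: C1(OH), C2(Ar, exo), O3, C4H2, C5(H), C6(Ar, endo), O7, C8H2; Ar = 3,4-dimethoxyphenyl; the target is (1S,2R,5R,6R).
2. Ring A is opened last at O3–C4 (Williamson etherification of a C2–OH/C4–OH pair); the C4 hydroxymethyl comes from anti-Markovnikov hydration of a C5=C4 exocyclic alkene on ring B.
3. Ring B is opened at C8–O7: C1(OH)–C8H2 is read as a 2,2-disubstituted oxirane (C1–O–C8) that the C6 benzylic hydroxyl opens at C8 (strain release); the oxirane is made in the same flask by Sharpless epoxidation of a C1=C8 alkene under direction of the C2 hydroxyl.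
4. Enabling feature: C2 (exo aryl) and C6 (endo aryl) are mirror-related, so the diene diol ArCH(OH)–C1(=C8H2)–C5(=C4H2)–CH(OH)Ar is an achiral meso compound that differs from gmelinol by one oxygen atom; the epoxidation is therefore a desymmetrization that creates C1 and fixes the absolute sense of C2 and C6 in one operation.
5. The meso diene diol comes from the meso 2-yne-1,4-diol by ethylene enyne metathesis, and that from two veratraldehydes and one ethynyl unit; ring B forms in step 3, ring A in step 5.

Key step: step 3

Step 1
Reactants: 1 3,4-dimethoxybenzaldehyde (veratraldehyde, 2 equiv in two portions); 2 ethynylmagnesium bromide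
Product: 4 meso-(1R,4S)-1,4-bis(3,4-dimethoxyphenyl)but-2-yne-1,4-diol, via bromomagnesium alkynyl alkoxide 3 (not isolated)
Conditions: 2 (1.0 equiv), THF, 0 °C, 1 (1.0 equiv); EtMgBr (1.1 equiv), 50 °C; 1 (1.0 equiv), 0→23 °C; aq NH4Cl; fractional crystallization
Reagents that add atoms: none
Why: Two successive 1,2-additions of alkynylmagnesium species to the non-enolizable aldehyde (acetylenic Grignard addition) assemble the symmetric diol; no 1,4-induction is expected across the linear alkyne, so both carbinol centres form without control and the achiral meso diastereomer has to be taken out of its mixture with the chiral one by crystallization.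

Step 2
Reactants: 4 meso-(1R,4S)-1,4-bis(3,4-dimethoxyphenyl)but-2-yne-1,4-diol; 5 ethylene
Product: 6 meso-(1R,4S)-1,4-bis(3,4-dimethoxyphenyl)-2,3-dimethylidenebutane-1,4-diol
Conditions: ethylene (4 atm), second-generation Grubbs catalyst RuCl2(=CHPh)(H2IMes)(PCy3) (5 mol %), CH2Cl2, 40 °C
Reagents that add atoms: none
Why: Ethylene–alkyne cross enyne metathesis, in which the ruthenium methylidene adds across the alkyne to a vinyl carbene that ethylene intercepts, should turn the internal alkyne into the 2,3-disubstituted buta-1,3-diene without touching the two carbinol centres, so the meso relationship is kept.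

Step 3
Reactants: 6 meso-(1R,4S)-1,4-bis(3,4-dimethoxyphenyl)-2,3-dimethylidenebutane-1,4-diol
Product: 8 (3S,5S)-5-(3,4-dimethoxyphenyl)-3-[(R)-(3,4-dimethoxyphenyl)(hydroxy)methyl]-4-methylideneoxolan-3-ol, via erythro epoxy diol 7 (not isolated)
Conditions: Ti(OiPr)4 (0.3 equiv), D-(−)-diisopropyl tartrate (0.36 equiv), t-BuOOH (1.2 equiv), 4 Å MS, CH2Cl2, −20 °C; then 23 °C
Reagents that add atoms: tert-butyl hydroperoxide, CC(C)(C)OO
Why: The D-tartrate-ligated tetravalent titanium tert-butylperoxide can bind either carbinol of meso-6 but should transfer oxygen fast only within the matched half, the (R)-carbinol and its own 1,1-disubstituted alkene, giving the erythro epoxy alkoxide 7; the oxygen of the other, (S)-configured carbinol then attacks the unsubstituted oxirane carbon C8 in an SN2 opening assisted by titanium chelation of the epoxy alkoxide, and release of the oxirane strain drives formation of the C8–O7 bond. The closest known reaction types are the Sharpless desymmetrization of meso bis(allylic) secondary alcohols, the Ti(OiPr)4-mediated opening of 2,3-epoxy alcohols at the carbon remote from the carbinol, and the cyclization of 3-methyl-3,4-epoxybutan-1-ol-type homoallylic epoxides to tetrahydrofuran-3-ols. Ring B closes in a 5-endo mode with respect to the oxirane (attack at the distal CH2 with the oxirane C–C bond inside the new ring), whereas the 4-exo alternative at the fully substituted C1 would give an oxetane. The only new stereocenter, C1, is set by the catalyst (the D-(−)-tartrate delivers oxygen to the face that gives 1S) in concert with the erythro preference relative to the bound C2 carbinol, while C2 and C6 keep their configuration and become the exo-aryl and endo-aryl centres because the directing and the ring-closing carbinol are of opposite sense. The step needs discrimination of the two enantiotopic halves, which the large rate gap between matched and mismatched secondary allylic alcohols in this epoxidation should secure, and C8-over-C1 regioselectivity, which the ring size (five against four) and the primary against fully substituted nature of the two oxirane carbons should secure.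

Step 4
Reactants: 8 (3S,5S)-5-(3,4-dimethoxyphenyl)-3-[(R)-(3,4-dimethoxyphenyl)(hydroxy)methyl]-4-methylideneoxolan-3-ol
Product: 10 (3S,4R,5R)-5-(3,4-dimethoxyphenyl)-3-[(R)-(3,4-dimethoxyphenyl)(hydroxy)methyl]-4-(hydroxymethyl)oxolan-3-ol, via primary alkylborane 9 (not isolated)
Conditions: BH3·THF (4 equiv), THF, 0→23 °C; then aq NaOH, H2O2, 0→23 °C
Reagents that add atoms: hydrogen peroxide, OO; borane–tetrahydrofuran, B.C1CCOC1 (boron only in 9)
Why: In this hydroboration–oxidation boron should go to the terminal carbon of the exocyclic alkene and hydrogen to C5 from the ring face that carries only the C1 oxygen and the C6 hydrogen, away from the C6 aryl group and the C1 aryl-carbinol chain on the other face, which sets C5–H cis to C1–OH (5R of the target) and places the new CH2OH cis to the C2 carbinol as ring A requires; the oxidation retains the configuration.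

Step 5
Reactants: 10 (3S,4R,5R)-5-(3,4-dimethoxyphenyl)-3-[(R)-(3,4-dimethoxyphenyl)(hydroxy)methyl]-4-(hydroxymethyl)oxolan-3-ol
Product: 12 (+)-gmelinol, via primary tosylate 11 (not isolated)
Conditions: TsCl (1.1 equiv), Et3N, DMAP (cat.), CH2Cl2, 0 °C; then t-BuOK, THF, 0→23 °C
Reagents that add atoms: 4-methylbenzenesulfonyl chloride, Cc1ccc(cc1)S(Cl)(=O)=O (tosyl group only in 11)
Why: Selective sulfonylation of the only primary hydroxyl followed by intramolecular Williamson etherification (5-exo-tet) by the C2 benzylic alkoxide should close ring A with retention at C2 and without acid that could epimerize the endo-aryl centre C6, the tertiary C1 alkoxide being able to give only a strained oxetane.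

**Compound list**

1 | 3,4-dimethoxybenzaldehyde (veratraldehyde) | COc1ccc(C=O)cc1OC | starting material
2 | ethynylmagnesium bromide | C#C[Mg]Br | starting material
3 | bromomagnesium 1-(3,4-dimethoxyphenyl)prop-2-yn-1-olate, racemic (not isolated) | COc1ccc(cc1OC)C(O[Mg]Br)C#C | intermediate
4 | meso-(1R,4S)-1,4-bis(3,4-dimethoxyphenyl)but-2-yne-1,4-diol | COc1ccc(cc1OC)[C@@H](O)C#C[C@@H](O)c1ccc(OC)c(OC)c1 | intermediate
5 | ethylene | C=C | starting material
6 | meso-(1R,4S)-1,4-bis(3,4-dimethoxyphenyl)-2,3-dimethylidenebutane-1,4-diol | COc1ccc(cc1OC)[C@@H](O)C(=C)C(=C)[C@@H](O)c1ccc(OC)c(OC)c1 | intermediate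
7 | (1S)-1-(3,4-dimethoxyphenyl)-2-{(2S)-2-[(R)-(3,4-dimethoxyphenyl)(hydroxy)methyl]oxiran-2-yl}prop-2-en-1-ol (erythro epoxy diol, not isolated) | COc1ccc(cc1OC)[C@@H](O)[C@@]1(CO1)C(=C)[C@@H](O)c1ccc(OC)c(OC)c1 | intermediate
8 | (3S,5S)-5-(3,4-dimethoxyphenyl)-3-[(R)-(3,4-dimethoxyphenyl)(hydroxy)methyl]-4-methylideneoxolan-3-ol | COc1ccc(cc1OC)[C@@H](O)[C@@]1(O)CO[C@@H](c2ccc(OC)c(OC)c2)C1=C | intermediate
9 | {[(2R,3R,4S)-2-(3,4-dimethoxyphenyl)-4-[(R)-(3,4-dimethoxyphenyl)(hydroxy)methyl]-4-hydroxyoxolan-3-yl]methyl}borane (shown in its simplest form, not isolated) | COc1ccc(cc1OC)[C@@H](O)[C@@]1(O)CO[C@@H](c2ccc(OC)c(OC)c2)[C@H]1CB | intermediate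
10 | (3S,4R,5R)-5-(3,4-dimethoxyphenyl)-3-[(R)-(3,4-dimethoxyphenyl)(hydroxy)methyl]-4-(hydroxymethyl)oxolan-3-ol | COc1ccc(cc1OC)[C@@H](O)[C@@]1(O)CO[C@@H](c2ccc(OC)c(OC)c2)[C@H]1CO | intermediate
11 | [(2R,3R,4S)-2-(3,4-dimethoxyphenyl)-4-[(R)-(3,4-dimethoxyphenyl)(hydroxy)methyl]-4-hydroxyoxolan-3-yl]methyl 4-methylbenzenesulfonate (not isolated) | COc1ccc(cc1OC)[C@@H](O)[C@@]1(O)CO[C@@H](c2ccc(OC)c(OC)c2)[C@H]1COS(=O)(=O)c1ccc(C)cc1 | intermediate
12 | (+)-gmelinol, (1S,2R,5R,6R)-2,6-bis(3,4-dimethoxyphenyl)-3,7-dioxabicyclo[3.3.0]octan-1-ol | COc1ccc([C@H]2OC[C@@H]3[C@H](c4ccc(OC)c(OC)c4)OC[C@]23O)cc1OC | target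

Total step count: 5. Longest linear sequence: 5 steps.

**Steps most likely to fail**

Step 3. The titanium Lewis acid may ionize the tertiary, allylic C1–O bond of the vinyl oxirane (SN1 or SN2' capture by isopropanol, the hydroperoxide or the neighbouring C2 hydroxyl) faster than the 5-endo closure takes place. Binding of both hydroxyls of the 1,4-diol to one titanium centre may also erode the discrimination between the enantiotopic halves.

The fallback sets out from 1 and returns at 8. It replaces the desymmetrization by two catalyst-controlled carbonyl alkynylations and the titanium cascade by a vanadium-directed epoxidation with a separate, fluoride-triggered ring closure; it also removes the need for the meso diol.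

- Enantioselective addition of trimethylsilylacetylene to 1 (Me2Zn, ProPhenol ligand of the sense that gives the S carbinol) should give (S)-1-(3,4-dimethoxyphenyl)-3-(trimethylsilyl)prop-2-yn-1-ol F1.
- Silylation (TBSCl, imidazole) gives the bis-silyl compound tert-butyl{[(1S)-1-(3,4-dimethoxyphenyl)-3-(trimethylsilyl)prop-2-yn-1-yl]oxy}dimethylsilane F2, and K2CO3/MeOH removes the alkynyl silyl group to give the terminal alkyne (R)-tert-butyl{[1-(3,4-dimethoxyphenyl)prop-2-yn-1-yl]oxy}dimethylsilane F3.
- Addition of F3 to a second molecule of 1 under the same conditions with the enantiomeric ligand should give the monoprotected (1R,4S)-4-{[tert-butyl(dimethyl)silyl]oxy}-1,4-bis(3,4-dimethoxyphenyl)but-2-yn-1-ol F4.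
- Ethylene and the second-generation Grubbs catalyst convert F4 into (1R,4S)-4-{[tert-butyl(dimethyl)silyl]oxy}-1,4-bis(3,4-dimethoxyphenyl)-2,3-dimethylidenebutan-1-ol F5.
- VO(acac)2/t-BuOOH epoxidation of F5, directed by the free allylic hydroxyl and erythro-selective because of A1,2 strain with the geminal substituent, should give the epoxy alcohol (R)-[(2S)-2-{(3S)-3-{[tert-butyl(dimethyl)silyl]oxy}-3-(3,4-dimethoxyphenyl)prop-1-en-2-yl}oxiran-2-yl](3,4-dimethoxyphenyl)methanol F6.
- Bu4NF buffered with AcOH frees the C6 hydroxyl, which closes ring B onto C8 (PPTS if needed) to give 8.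

Step 2. Chelation of the ruthenium carbene by the two propargylic hydroxyls and shielding of the alkyne by two secondary benzylic carbons may stall the alkyne insertion. Ruthenium hydride formed on catalyst decay may also isomerize the allylic alcohols of the product to ketones.

The fallback sets out from 1 and returns at 6; it builds the diene by two SE2' carbonyl additions instead of metathesis. Indium powder, 1,4-dibromobut-2-yne and 1 (2 equiv) in DMF at 23 °C (Barbier conditions) should first give the allenyl bromide 2-(bromomethyl)-1-(3,4-dimethoxyphenyl)buta-2,3-dien-1-ol F7. Its allylic bromide is metalated again and adds a second molecule of 1 through the central allene carbon, giving the 2,3-disubstituted diene diol directly. As in step 1, no control of the relative configuration is expected, and meso-6 is separated from the chiral diastereomer by crystallization or chromatography.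

Step 1. The absence of 1,4-induction gives both diastereomers, and co-crystallization may prevent isolation of pure meso-4.

The fallback sets out from 1 and 2 (addition run as in step 1, product not crystallized) and returns at 4; it sorts the stereoisomers chemically instead of physically. The crude diol mixture is acylated with vinyl acetate and Burkholderia cepacia lipase in t-BuOMe. Because the enzyme acylates carbinols of one configuration only, the meso diol should stop at the monoacetate (1S,4R)-4-hydroxy-1,4-bis(3,4-dimethoxyphenyl)but-2-yn-1-yl acetate F8, while one enantiomer of the chiral diastereomer is acylated twice and the other not at all. The three acylation levels differ strongly in polarity and should separate on silica gel; K2CO3/MeOH then returns F8 to 4. Which carbinol the enzyme prefers is immaterial here.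

Further compounds
F1 | step 3 | (S)-1-(3,4-dimethoxyphenyl)-3-(trimethylsilyl)prop-2-yn-1-ol | C[Si](C)(C)C#C[C@@H](O)c1ccc(OC)c(OC)c1
F2 | step 3 | tert-butyl{[(1S)-1-(3,4-dimethoxyphenyl)-3-(trimethylsilyl)prop-2-yn-1-yl]oxy}dimethylsilane | C[Si](C)(C)C#C[C@@H](O[Si](C)(C)C(C)(C)C)c1ccc(OC)c(OC)c1
F3 | step 3 | (R)-tert-butyl{[1-(3,4-dimethoxyphenyl)prop-2-yn-1-yl]oxy}dimethylsilane | C#C[C@@H](O[Si](C)(C)C(C)(C)C)c1ccc(OC)c(OC)c1
F4 | step 3 | (1R,4S)-4-{[tert-butyl(dimethyl)silyl]oxy}-1,4-bis(3,4-dimethoxyphenyl)but-2-yn-1-ol | COc1ccc(cc1OC)[C@@H](O)C#C[C@@H](O[Si](C)(C)C(C)(C)C)c1ccc(OC)c(OC)c1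
F5 | step 3 | (1R,4S)-4-{[tert-butyl(dimethyl)silyl]oxy}-1,4-bis(3,4-dimethoxyphenyl)-2,3-dimethylidenebutan-1-ol | COc1ccc(cc1OC)[C@@H](O)C(=C)C(=C)[C@@H](O[Si](C)(C)C(C)(C)C)c1ccc(OC)c(OC)c1
F6 | step 3 | (R)-[(2S)-2-{(3S)-3-{[tert-butyl(dimethyl)silyl]oxy}-3-(3,4-dimethoxyphenyl)prop-1-en-2-yl}oxiran-2-yl](3,4-dimethoxyphenyl)methanol | COc1ccc(cc1OC)[C@@H](O)[C@@]1(CO1)C(=C)[C@@H](O[Si](C)(C)C(C)(C)C)c1ccc(OC)c(OC)c1
F7 | step 2 | 2-(bromomethyl)-1-(3,4-dimethoxyphenyl)buta-2,3-dien-1-ol (racemic) | COc1ccc(cc1OC)C(O)C(CBr)=C=C
F8 | step 1 | (1S,4R)-4-hydroxy-1,4-bis(3,4-dimethoxyphenyl)but-2-yn-1-yl acetate | COc1ccc(cc1OC)[C@@H](O)C#C[C@@H](OC(C)=O)c1ccc(OC)c(OC)c1
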